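## Retrosynthetic overview

1. The target is the 9-O-isovalerate of (+)-lariciresinol 13 (C7–C9: half whose aryl group sits on the ring; C7'–C9': benzyl half). The ester is made last, by a chemoselective Mitsunobu reaction on the primary alcohol.
2. Enabling feature: on the oxolane (O–C7–C8–C8'–C9') the CH2–O arm on C8 and the benzylic CH2 (C7') on C8' are cis on adjacent ring carbons. O9 and C7' can therefore be tied into a second, temporary oxolane, so the target is a seco-furofuran. 13 then comes from the C2-symmetric cis-fused 3,7-dioxabicyclo[3.3.0]octane 12 by hydrogenolysis of one benzylic C–O bond, as in the biosynthesis.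
3. Key disconnection: 12 is cut at C8–C8' and at O–C7 together, which leads back to the acyclic epoxy cinnamyl ether 9. In the forward sense the tether oxolane (O–C7'–C8'–C8–C9) closes first, then the oxolane of the target (O–C7–C8–C8'–C9').
4. 9 is made from epoxy alcohol 4 and cinnamyl bromide 8, both derived from O-benzylvanillin 1. C7' (from a Sharpless kinetic resolution) is the only stereocentre brought in; it relays to C8', C8 and C7 and is erased in step 8.

Key step: step 7

Remark: lignan numbering is used throughout; the natural-product name counts the ester-bearing carbon as 9', which is C9 here.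

## Route

Step 1
Reactants: 1 4-(benzyloxy)-3-methoxybenzaldehyde; 2 vinylmagnesium bromide
Product: 3 rac-1-[4-(benzyloxy)-3-methoxyphenyl]prop-2-en-1-ol
Conditions: THF, −78 → 0 °C; aq NH4Cl
Reagents that add atoms: none
Why: Grignard 1,2-addition of the vinyl nucleophile to the aryl aldehyde is clean at low temperature; the new carbinol centre (the future C7') forms racemic and is resolved in step 2.

Step 2
Reactants: 3 rac-1-[4-(benzyloxy)-3-methoxyphenyl]prop-2-en-1-ol
Product: 4 (R)-[4-(benzyloxy)-3-methoxyphenyl][(2S)-oxiran-2-yl]methanol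
Conditions: Ti(OiPr)4 (0.1 equiv), D-(−)-diisopropyl tartrate (0.15 equiv), t-BuOOH (0.45 equiv), 4 Å molecular sieves, CH2Cl2, −20 °C; aq FeSO4/tartaric acid
Reagents that add atoms: tert-butyl hydroperoxide, CC(C)(C)OO
Why: Sharpless asymmetric epoxidation run as a kinetic resolution: with the D-(−)-tartrate the (S)-enantiomer of 3 should be epoxidised much faster and anti (erythro) selectively, so the carbinol centre of 4 is R by resolution and the oxirane centre S by reagent control, while the (R)-alcohol stays behind and conversion is held below one half.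

Step 3
Reactants: 1 4-(benzyloxy)-3-methoxybenzaldehyde; 5 triethyl phosphonoacetate
Product: 6 ethyl (2E)-3-[4-(benzyloxy)-3-methoxyphenyl]prop-2-enoate
Conditions: NaH, THF, 0 °C → rt
Reagents that add atoms: none
Why: Horner–Wadsworth–Emmons olefination with a stabilised phosphonate anion should give the (E)-cinnamate; no stereocentre is formed.

Step 4
Reactants: 6 ethyl (2E)-3-[4-(benzyloxy)-3-methoxyphenyl]prop-2-enoate
Product: 7 (2E)-3-[4-(benzyloxy)-3-methoxyphenyl]prop-2-en-1-ol
Conditions: iBu2AlH (2.2 equiv), CH2Cl2, −78 °C; aq potassium sodium tartrate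
Reagents that add atoms: none
Why: 1,2-reduction of the α,β-unsaturated ester by the aluminium hydride at low temperature gives the allylic alcohol without touching the alkene or the benzyl ether.

Step 5
Reactants: 7 (2E)-3-[4-(benzyloxy)-3-methoxyphenyl]prop-2-en-1-ol
Product: 8 1-(benzyloxy)-4-[(1E)-3-bromoprop-1-en-1-yl]-2-methoxybenzene
Conditions: PBr3 (0.4 equiv), Et2O, 0 °C; used crude at once
Reagents that add atoms: phosphorus tribromide, BrP(Br)Br
Why: bromination of the primary allylic alcohol with PBr3 (SN2 displacement of the phosphite ester) gives the cinnamyl bromide, which is used immediately because the electron-rich allylic bromide ionises easily.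

Step 6
Reactants: 4 (R)-[4-(benzyloxy)-3-methoxyphenyl][(2S)-oxiran-2-yl]methanol; 8 1-(benzyloxy)-4-[(1E)-3-bromoprop-1-en-1-yl]-2-methoxybenzene
Product: 9 (2S)-2-[(R)-[4-(benzyloxy)-3-methoxyphenyl]{[(2E)-3-[4-(benzyloxy)-3-methoxyphenyl]prop-2-en-1-yl]oxy}methyl]oxirane
Conditions: NaH, n-Bu4NI (cat.), THF–DMF, 0 °C
Reagents that add atoms: none
Why: Williamson ether synthesis: the sodium alkoxide of 4 is alkylated at the primary carbon of the reactive allylic bromide at 0 °C in an aprotic medium, where Payne rearrangement of the epoxy alkoxide should not compete (as in routine O-benzylation of 2,3-epoxy alcohols), and neither stereocentre is touched.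

Step 7
Reactants: 9 (2S)-2-[(R)-[4-(benzyloxy)-3-methoxyphenyl]{[(2E)-3-[4-(benzyloxy)-3-methoxyphenyl]prop-2-en-1-yl]oxy}methyl]oxirane
Product: 12 (1S,3aR,4S,6aR)-1,4-bis[4-(benzyloxy)-3-methoxyphenyl]tetrahydro-1H,3H-furo[3,4-c]furan, via β-titanoxy C8' radical 10 (not isolated), via benzylic iodide 11 (not isolated)
Conditions: Cp2TiCl (2.2 equiv, from Cp2TiCl2 and Zn dust in THF, decanted from Zn), slow addition to 9, THF, rt; then I2 (1.2 equiv), rt → 50 °C; aq NaH2PO4/Na2S2O3
Reagents that add atoms: none
Why: Cp2TiCl (trivalent titanium) opens the oxirane of 9 by single-electron transfer at the more substituted C–O bond to give the planar β-titanoxy radical 10 at C8' (either oxirane epimer would give the same radical), which adds 5-exo-trig to the styrene carbon C8 and so closes the tether oxolane (O–C7'–C8'–C8–C9). The benzylic C7 radical is trapped by a second Cp2TiCl, iodine converts the benzyl–titanium bond into the benzylic iodide 11, and the titanium alkoxide on C9' displaces iodide in a 5-exo-tet closure of the second oxolane (O–C7–C8–C8'–C9'), a radical–polar crossover that forms C8'–C8 and O–C7 in one flask. The closest known reaction type is the Cp2TiCl-mediated epoxide-opening radical cyclisation of epoxy cinnamyl ethers with iodine-induced etherification to furofurans, and the order of events (radical C8–C8' bond, then oxygen attack on a quinone-methide-like benzylic carbon) copies the biosynthesis of the skeleton. C8' and C8 are set by the resolved centre C7': in the chair-like 5-exo transition state the C7' aryl group lies pseudo-equatorial, which puts the CH2O–Ti arm on C8' trans to it and cis to the new benzylic arm on C8. C7 is set in the polar closure: only a cis arm can reach C7, and since the p-alkoxybenzylic iodide ionises and epimerises easily, both C7 epimers of 11 should funnel into the cis-fused bicycle with the aryl group exo (7S). The step needs regioselective oxirane opening (secondary over primary radical), 5-exo over 6-endo addition and cyclisation faster than reduction of 10 by Cp2TiCl; the substitution of the oxirane, the benzylic stabilisation at C7 and the slow addition of the reagent secure these.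

Step 8
Reactants: 12 (1S,3aR,4S,6aR)-1,4-bis[4-(benzyloxy)-3-methoxyphenyl]tetrahydro-1H,3H-furo[3,4-c]furan
Product: 13 4-[(2S,3R,4R)-4-(4-hydroxy-3-methoxybenzyl)-3-(hydroxymethyl)oxolan-2-yl]-2-methoxyphenol ((+)-lariciresinol)
Conditions: H2 (1 atm), 10% Pd/C, EtOAc–EtOH, rt; stopped when 13 is at its maximum
Reagents that add atoms: none
Why: heterogeneous hydrogenolysis removes the two aryl benzyl ethers quickly and then cleaves one benzylic ring C–O bond (the laboratory counterpart of the reductase step of the biosynthesis); because 12 is C2-symmetric its two oxolanes are homotopic and either cleavage gives the same triol 13, no stereocentre is formed or touched (the relay centre C7' becomes CH2), and the reaction is stopped before the second ring opens.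

Step 9
Reactants: 13 (+)-lariciresinol; 14 3-methylbutanoic acid
Product: 15 [(2S,3R,4R)-2-(4-hydroxy-3-methoxyphenyl)-4-(4-hydroxy-3-methoxybenzyl)oxolan-3-yl]methyl 3-methylbutanoate ((+)-9'-isovaleroxylariciresinol)
Conditions: PPh3, DIAD, THF, 0 °C → rt
Reagents that add atoms: none
Why: Mitsunobu esterification: the far more acidic carboxylic acid is deprotonated by the PPh3–DIAD betaine ahead of the phenols and only the aliphatic primary alcohol forms an alkoxyphosphonium ion, so the carboxylate displaces it at C9 and the phenols should stay free; no stereocentre is involved.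

## Compound list

1 | 4-(benzyloxy)-3-methoxybenzaldehyde (O-benzylvanillin) | COc1cc(C=O)ccc1OCc1ccccc1 | starting material
2 | vinylmagnesium bromide | C=C[Mg]Br | starting material
3 | rac-1-[4-(benzyloxy)-3-methoxyphenyl]prop-2-en-1-ol | COc1cc(C(O)C=C)ccc1OCc1ccccc1 | intermediate
4 | (R)-[4-(benzyloxy)-3-methoxyphenyl][(2S)-oxiran-2-yl]methanol | COc1cc(ccc1OCc1ccccc1)[C@@H](O)[C@@H]1CO1 | intermediate
5 | triethyl phosphonoacetate | CCOC(=O)CP(=O)(OCC)OCC | starting material
6 | ethyl (2E)-3-[4-(benzyloxy)-3-methoxyphenyl]prop-2-enoate | CCOC(=O)/C=C/c1ccc(OCc2ccccc2)c(OC)c1 | intermediate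
7 | (2E)-3-[4-(benzyloxy)-3-methoxyphenyl]prop-2-en-1-ol | OC/C=C/c1ccc(OCc2ccccc2)c(OC)c1 | intermediate
8 | 1-(benzyloxy)-4-[(1E)-3-bromoprop-1-en-1-yl]-2-methoxybenzene | BrC/C=C/c1ccc(OCc2ccccc2)c(OC)c1 | intermediate
9 | (2S)-2-[(R)-[4-(benzyloxy)-3-methoxyphenyl]{[(2E)-3-[4-(benzyloxy)-3-methoxyphenyl]prop-2-en-1-yl]oxy}methyl]oxirane | COc1cc(ccc1OCc1ccccc1)[C@@H](OC/C=C/c1ccc(OCc2ccccc2)c(OC)c1)[C@@H]1CO1 | intermediate
10 | β-titanoxy C8' radical from 9 (oxirane opened, C7' unchanged), as its Cp2Ti(Cl) alkoxide | COc1cc(ccc1OCc1ccccc1)[C@@H](OC/C=C/c1ccc(OCc2ccccc2)c(OC)c1)[CH]C[O-].[Ti+4].[Cl-].c1cc[cH-]c1.c1cc[cH-]c1 | intermediate (not isolated)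
11 | Cp2Ti(Cl) alkoxide of {(2S,3R,4R)-2-[4-(benzyloxy)-3-methoxyphenyl]-4-{[4-(benzyloxy)-3-methoxyphenyl](iodo)methyl}oxolan-3-yl}methanol, both C7 epimers | COc1cc(ccc1OCc1ccccc1)[C@@H]1[C@@H](C[O-])[C@@H](C(I)c2ccc(OCc3ccccc3)c(OC)c2)CO1.[Ti+4].[Cl-].c1cc[cH-]c1.c1cc[cH-]c1 | intermediate (not isolated)
12 | (1S,3aR,4S,6aR)-1,4-bis[4-(benzyloxy)-3-methoxyphenyl]tetrahydro-1H,3H-furo[3,4-c]furan (O,O'-dibenzyl ether of (+)-pinoresinol) | COc1cc(ccc1OCc1ccccc1)[C@@H]1[C@H]2CO[C@H](c3ccc(OCc4ccccc4)c(OC)c3)[C@H]2CO1 | intermediate
13 | 4-[(2S,3R,4R)-4-(4-hydroxy-3-methoxybenzyl)-3-(hydroxymethyl)oxolan-2-yl]-2-methoxyphenol ((+)-lariciresinol) | COc1cc(C[C@H]2CO[C@H](c3ccc(O)c(OC)c3)[C@H]2CO)ccc1O | intermediate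
14 | 3-methylbutanoic acid (isovaleric acid) | CC(C)CC(=O)O | starting material
15 | [(2S,3R,4R)-2-(4-hydroxy-3-methoxyphenyl)-4-(4-hydroxy-3-methoxybenzyl)oxolan-3-yl]methyl 3-methylbutanoate | COc1cc(C[C@H]2CO[C@H](c3ccc(O)c(OC)c3)[C@H]2COC(=O)CC(C)C)ccc1O | target

## Step count and risks

Total steps: 9. Longest linear sequence: 7 steps (steps 3, 4, 5, 6, 7, 8, 9, from 1).

Steps most likely to fail:

1. Step 7 (key cascade). What may go wrong: reduction of the C8' radical by a second Cp2TiCl and β-elimination of the titanoxy group (deoxygenation) before it cyclises, incomplete oxidative closure of the second ring after iodine is added, or loss of trans/cis control in the 5-exo addition. Fallback (sets out from 9, comes back at 13): the oxidative termination is dropped. The same Cp2TiCl-mediated epoxide opening and 5-exo cyclisation is ended by protonation (Cp2TiCl, THF, rt; then dilute aq H2SO4), a known reductive radical cyclisation. It leaves the oxolane built on the pre-existing C7'–O ether and the C9' oxygen as a free primary alcohol, and should give lariciresinol dibenzyl ether F1. Hydrogenolysis of the two aryl benzyl ethers only (H2, 10% Pd/C, EtOAc, short contact) then gives 13.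

2. Step 8 (mono-hydrogenolysis). What may go wrong: over-reduction, with the second benzylic C–O bond cleaved at a similar rate, and acid-promoted epimerisation or Friedel–Crafts cyclisation at the benzylic ring carbon on the catalyst. Fallback (sets out from 12, comes back at 15): homogeneous ionic hydrogenation with the hydride donor as limiting reagent (Et3SiH 1.0 equiv, BF3·OEt2, CH2Cl2, −78 °C). It opens one oxolane by ionisation of a p-alkoxybenzylic C–O bond and hydride capture while the benzyl ethers stay on, so lariciresinol dibenzyl ether F1 (the compound of the first fallback) can be separated from unchanged 12, which is recycled. Acylation of its only free hydroxyl (isovaleryl chloride, pyridine, DMAP cat., CH2Cl2, 0 °C) gives the dibenzyl ether of the target F2. Brief hydrogenolysis (H2, 10% Pd/C, EtOAc) removes the aryl benzyl ethers and gives 15. This path also avoids the chemoselective esterification of step 9.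

3. Step 2 (kinetic resolution). What may go wrong: slow epoxidation of the monosubstituted vinyl group and titanium-promoted ionisation and opening of the electron-rich benzylic epoxy alcohol, which would erode yield and enantiomeric purity. Fallback (sets out from 3, comes back at 12): enzymatic kinetic resolution (immobilised Candida antarctica lipase B, vinyl acetate, MTBE, rt) acylates the (R)-enantiomer and leaves (S)-1-[4-(benzyloxy)-3-methoxyphenyl]prop-2-en-1-ol F3. Hydroxyl-directed epoxidation without a chiral reagent (mCPBA, NaHCO3, CH2Cl2, 0 °C → rt) gives 4 together with its oxirane epimer F4. The mixture is alkylated with 8 under the conditions of step 6 to 9 and its oxirane epimer F5. Because both epimers open to the same planar radical 10 in step 7, the mixture should converge on 12.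

## Further compounds

F1 | step 7 | [(2S,3R,4R)-2-[4-(benzyloxy)-3-methoxyphenyl]-4-[4-(benzyloxy)-3-methoxybenzyl]oxolan-3-yl]methanol (lariciresinol dibenzyl ether) | COc1cc(C[C@H]2CO[C@H](c3ccc(OCc4ccccc4)c(OC)c3)[C@H]2CO)ccc1OCc1ccccc1
F2 | step 8 | [(2S,3R,4R)-2-[4-(benzyloxy)-3-methoxyphenyl]-4-[4-(benzyloxy)-3-methoxybenzyl]oxolan-3-yl]methyl 3-methylbutanoate | COc1cc(C[C@H]2CO[C@H](c3ccc(OCc4ccccc4)c(OC)c3)[C@H]2COC(=O)CC(C)C)ccc1OCc1ccccc1
F3 | step 2 | (S)-1-[4-(benzyloxy)-3-methoxyphenyl]prop-2-en-1-ol | COc1cc(ccc1OCc1ccccc1)[C@@H](O)C=C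
F4 | step 2 | (R)-[4-(benzyloxy)-3-methoxyphenyl][(2R)-oxiran-2-yl]methanol | COc1cc(ccc1OCc1ccccc1)[C@@H](O)[C@H]1CO1
F5 | step 2 | (2R)-2-[(R)-[4-(benzyloxy)-3-methoxyphenyl]{[(2E)-3-[4-(benzyloxy)-3-methoxyphenyl]prop-2-en-1-yl]oxy}methyl]oxirane | COc1cc(ccc1OCc1ccccc1)[C@@H](OC/C=C/c1ccc(OCc2ccccc2)c(OC)c1)[C@H]1CO1
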